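A leftover opens this: after 30.0 h the gamma run still holds 18.8% of its starting material, beside 38.5% of target.

| setting | beta | theta | gamma | dawn | midnight |
|---|---|---|---|---|---|
| starting material | 0.93 M | 0.93 M | 0.56 M | 0.30 M | 0.93 M |
| reagent | 0.35 M | 1.8 M | 2.33 M | 0.600 M | 2.33 M |
| remark | run made earlier | run made earlier | run made earlier |  |  |
| time |  |  |  | 20 h | 40 h |

| run | time / h | target / % | starting material / % |
|---|---|---|---|
| beta | 2.50 | 0.9 | 58.7 |
| beta | 3.00 | 1.0 | 53.7 |
| beta | 5.00 | 0 | 43.1 |
| beta | 8.00 | 1.6 | 37.4 |
| beta | 12.0 | 2.7 | 31.9 |
| beta | 20.0 | 7.5 | 24.0 |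
| beta | 30.0 | 7.7 | 22.1 |
| theta | 1.50 | 0 | 68.2 |
| theta | 4.00 | 4.3 | 44.8 |
| theta | 8.00 | 10.1 | 33.4 |
| theta | 12.0 | 12.9 | 29.0 |
| theta | 15.0 | 16.8 | 24.4 |
| theta | 20.0 | 21.4 | 23.2 |
| theta | 30.0 | 29.4 | 17.7 |
| gamma | 2.50 | 0.8 | 60.1 |
| gamma | 4.00 | 5.0 | 49.3 |
| gamma | 8.00 | 11.9 | 36.7 |
| gamma | 15.0 | 23.1 | 26.0 |
| gamma | 30.0 | 38.5 | 18.8 |

(scatter of a reading: 1 percentage point)



- which of the two ends with the higher amount of target, in percent of the starting material charged ("neither" if they lie within 2 percentage points) (dawn / midnight / neither)
- target at the end, in percent of the starting material charged, dawn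
- target at the end, in percent of the starting material charged, midnight

**Which balance do we write?** That of the starting material, the limiting reagent in dawn and in midnight. Midnight charges 0.93 M of it, less than the 2.33 M of reagent. Dawn charges 0.30 M of it, less than the 0.600 M of reagent. Starting material and target are counted as fractions of the starting material charged.

**Does gamma's balance close?** No. Its last reading leaves 42.7% of the charge in neither column.

**So what can you say about target?** Its late gain can be compared with the reagent and the starting material standing. From 15.0 h to 30.0 h, gamma gives 0.0197 M⁻¹ h⁻¹. I call this the capture constant: fraction of target gained per hour, per molar of charged reagent, per fraction of starting material standing.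

**Is that one run's accident?** Theta, from 20.0 h to 30.0 h, gives 0.0217 M⁻¹ h⁻¹, with different reagent and a different charge.

**Does it hold from the start?** No. Theta reads 0% target at 1.50 h with 68.2% starting material standing. So I use it late, from a later reading.

**Your numbers?** For dawn I scale the readings at its own time by reagent. Theta gives 7.13% and beta gives 12.9%, and I take the middle, 10.0%. For midnight, theta's reading at 20.0 h scales to 27.7%. The remaining 20.0 h then add 16 percentage points, with theta's 17.7% as the mean starting material. That makes 43.9% for midnight, more than my figure for dawn.

The forecast said midnight, with 7% for dawn and 44% for midnight, and reasoned “Target appears slowly after a short lag”.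

The flask gives midnight: dawn 9.80%, midnight 39.8%.

    starting material + reactive form → side product (k = 0.0330 M⁻¹ h⁻¹)
    2 starting material → homo dimer (k = 0.0330 M⁻¹ h⁻¹)
    starting material ⇌ reactive form (K = 1.20, k = 0.210 h⁻¹)
    reagent + reactive form → target (k = 0.0210 M⁻¹ h⁻¹)

Midnight has not come to rest at 40.0 h. Starting material stands at 10.7%, reactive form at 11.8%, and reagent at 84.1% of its own charge. Over midnight's second half, the capture constant with the flask's starting material gives 14 points, and the flask's gain is 14 points. Over dawn's second half it gives 4.4 points, against the flask's 5.2 points. Left ten times as long, dawn reaches 45.7% target with 7.01% starting material, and midnight reaches 59.3% with 0.00670%.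

(The readings stem from a simulated flask with made-up constants, noise included.)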